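The cycloheptenone ring (C1, C5 to C10, daucane numbering) is divided into a four-carbon diene, C7=C6–C5=C1, which spans the ring fusion and is built on the cyclopentene that already holds the C4 carbinol, and a three-carbon unit, C8–C9–C10, that brings the ketone. One catalyst-controlled tandem cyclopropanation/Cope rearrangement (a formal (4+3) cycloaddition) of a silyloxyvinyl diazoacetate with this semicyclic diene closes the seven-membered ring, sets quaternary C1 and delivers C9 as a masked ketone and C8 bearing an ester that later admits the methyl group and is lost. C4 is bought as (S)-terpinen-4-ol; C5 and C6 are relayed from it.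

Key step: step 7

Numbering used for atoms: C1 = methyl-bearing quaternary ring-fusion carbon; C2, C3 = cyclopentane CH2; C4 = carbinol carbon with isopropyl; C5 = ring-fusion CH; C6 = ester-bearing CH; C7 = enone CH; C8 = methyl-bearing enone carbon; C9 = ketone carbon; C10 = CH2 between C9 and C1.

Assumption: (S)-(+)-terpinen-4-ol is bought as the single enantiomer; any minor enantiomer would be turned by the chiral catalyst of step 7 into a diastereomer that is removed there.

Step 1
Reactants: 1 (S)-(+)-terpinen-4-ol
Product: 2 (S)-terpinen-4-ol triethylsilyl ether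
Conditions: TESOTf, 2,6-lutidine, CH2Cl2, 0 °C → rt
Reagents that add atoms: triethylsilyl trifluoromethanesulfonate, CC[Si](CC)(CC)OS(=O)(=O)C(F)(F)F
Why: Silylation of the tertiary alcohol with a silyl triflate and a hindered pyridine base protects the hydroxyl for the carbenoid step; the bought C4 stereocenter is not touched.

Step 2
Reactants: 2 (S)-terpinen-4-ol triethylsilyl ether
Product: 3 (S)-3-isopropyl-6-oxo-3-(triethylsilyloxy)heptanal
Conditions: O3, CH2Cl2/MeOH, −78 °C; then Me2S, −78 °C → rt
Reagents that add atoms: ozone, [O-][O+]=O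
Why: Ozonolysis with reductive work-up cleaves the only alkene to the 1,6-keto aldehyde and leaves the silyl ether and the quaternary carbinol carbon alone.

Step 3
Reactants: 3 (S)-3-isopropyl-6-oxo-3-(triethylsilyloxy)heptanal
Product: 4 (R)-5-isopropyl-2-methyl-5-(triethylsilyloxy)cyclopent-1-ene-1-carbaldehyde
Conditions: piperidine (cat.), AcOH (cat.), benzene, 60 °C
Reagents that add atoms: none
Why: Amine-catalysed intramolecular aldol condensation, in which the enamine of the aldehyde attacks the methyl ketone (5-exo) and dehydration gives the tetrasubstituted enal, as in the standard conversion of 1-methylcyclohexene ozonolysis products into 2-methylcyclopent-1-enecarbaldehydes; the carbinol carbon is quaternary and keeps its configuration (the descriptor changes from S to R only through the priorities).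

Step 4
Reactants: 4 (R)-5-isopropyl-2-methyl-5-(triethylsilyloxy)cyclopent-1-ene-1-carbaldehyde
Product: 5 (R)-triethyl[(1-isopropyl-3-methyl-2-vinylcyclopent-2-en-1-yl)oxy]silane
Conditions: Ph3PCH3Br, KOtBu, THF, 0 °C → rt
Reagents that add atoms: methyltriphenylphosphonium bromide, C[P+](c1ccccc1)(c1ccccc1)c1ccccc1.[Br-]
Why: Wittig methylenation of the unsaturated aldehyde gives the semicyclic diene C7=C6–C5=C1; no stereocenter is formed.

Step 5
Reactants: 6 benzyl acetoacetate
Product: 7 benzyl 2-diazo-3-oxobutanoate
Conditions: 4-acetamidobenzenesulfonyl azide, Et3N, MeCN, 0 °C → rt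
Reagents that add atoms: 4-acetamidobenzenesulfonyl azide, CC(=O)Nc1ccc(cc1)S(=O)(=O)N=[N+]=[N-]
Why: Regitz diazo transfer to the active methylene group of the β-keto ester.

Step 6
Reactants: 7 benzyl 2-diazo-3-oxobutanoate
Product: 8 benzyl 3-(tert-butyldimethylsilyloxy)-2-diazobut-3-enoate
Conditions: TBSOTf, Et3N, CH2Cl2, 0 °C
Reagents that add atoms: tert-butyldimethylsilyl trifluoromethanesulfonate, CC(C)(C)[Si](C)(C)OS(=O)(=O)C(F)(F)F
Why: Soft enolisation and O-silylation of the acetyl group (silyl triflate, amine base) gives the silyloxyvinyl diazoacetate, a donor/acceptor carbenoid precursor.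

Step 7
Reactants: 5 (R)-triethyl[(1-isopropyl-3-methyl-2-vinylcyclopent-2-en-1-yl)oxy]silane; 8 benzyl 3-(tert-butyldimethylsilyloxy)-2-diazobut-3-enoate
Product: 10 hydroazulene cycloadduct (C5=C6 and C8=C9; benzyl ester on C8; OTBS on C9; OTES and isopropyl on C4; methyl on quaternary C1 syn to O4), via cis-divinylcyclopropane 9 (not isolated)
Conditions: Rh2(S-PTAD)4 [dirhodium tetrakis((S)-(1-adamantyl)(N-phthalimido)acetate)] (1 mol %), 8 (2 equiv, slow addition), hexanes, −20 °C → rt; then PhMe, 100 °C
Reagents that add atoms: none
Why: The donor/acceptor rhodium carbenoid from 8 cyclopropanates the only unhindered alkene of 5, the terminal vinyl group C6=C7, to give the cis-divinylcyclopropane 9 (C7–C8 made), and on warming 9 undergoes a Cope rearrangement through a boat transition state that makes C10–C1 and breaks C6–C8. The closest known reaction type is the catalyst-controlled tandem cyclopropanation/Cope rearrangement (formal (4+3) cycloaddition) of silyloxyvinyl diazoacetates with semicyclic dienes whose ring terminus is fully substituted. The seven-membered ring is closed by this concerted [3,3]-sigmatropic shift, a union of a three-carbon and a four-carbon unit in which both alkenyl groups lie endo over the cyclopropane. The only new stereocenter that persists, quaternary C1, is set by the catalyst: by analogy with its known sense on monosubstituted alkenes, Rh2(S-PTAD)4 should select the face of the vinyl group that gives 9 with C8 R and C6 S, and the boat geometry relays this to C1, the C4 center being a spectator. The step needs chemoselectivity for the vinyl group over the tetrasubstituted alkene and over C–H insertion, and the cis arrangement of the two alkenyl groups that donor/acceptor carbenoids normally give; the steric difference between the two alkenes and the silyl protection of the C4 hydroxyl should secure these. The inward methyl group on C1 slows the Cope step, which is why heating is planned.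

Step 8
Reactants: 10 hydroazulene cycloadduct
Product: 13 C6 ketone (C5 epimers; C8=C9 silyl enol ether and benzyl ester retained), via alkylborane 11 (not isolated), via C6 alcohol 12 (not isolated)
Conditions: BH3·THF, THF, 0 °C → rt; then NMO·H2O, (n-Pr4N)RuO4 (5 mol %), CH2Cl2, rt
Reagents that add atoms: N-methylmorpholine N-oxide, C[N+]1([O-])CCOCC1
Why: Hydroboration puts boron on C6, the only alkene carbon that is not flanked by two quaternary centers; N-oxide oxidation of the C–B bond and perruthenate oxidation of the alcohol then give the C6 ketone in one flask, and the transient C5 and C6 centers are not relied on, because C6 becomes sp2 and C5 is corrected in steps 12 and 13.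

Step 9
Reactants: 13 C6 ketone
Product: 15 C8-methylated β-keto benzyl ester (6,9-diketone; C5 and C8 epimers), via ammonium enolate 14 (not isolated)
Conditions: Bu4NF (1.1 equiv), MeI, THF, −78 → 0 °C
Reagents that add atoms: iodomethane, CI
Why: Fluoride cleaves the silyl enol ether of the β-keto ester and the tetrabutylammonium enolate is C-methylated at C8 by iodomethane (enolate alkylation); the C8 center is erased later and the tertiary triethylsilyl ether should survive the cold, near-stoichiometric fluoride.

Step 10
Reactants: 15 C8-methylated β-keto benzyl ester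
Product: 17 4-(triethylsilyloxy)-6,9-diketone with methyl on C8 (C5 and C8 epimers), via β-keto acid 16 (not isolated)
Conditions: H2 (1 atm), Pd/C, EtOAc, rt; then 50 °C
Reagents that add atoms: none
Why: Hydrogenolysis of the benzyl ester and decarboxylation of the β-keto acid leave the methyl group alone on C8 under neutral conditions that spare the β-silyloxy ketone; the C8 epimer mixture is erased in step 11.

Step 11
Reactants: 17 4-(triethylsilyloxy)-6,9-diketone
Product: 18 4-(triethylsilyloxy)-7-ene-6,9-dione (C5 epimers)
Conditions: IBX, DMSO, 70 °C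
Reagents that add atoms: none
Why: IBX dehydrogenation of the 1,4-diketone can only take place across C7–C8, because C5 and C10 are attached to quaternary carbons and have no β-hydrogen, and it should give the ring enedione with the methyl group on C8.

Step 12
Reactants: 18 4-(triethylsilyloxy)-7-ene-6,9-dione
Product: 19 4-hydroxy-7-ene-6,9-dione (trans ring fusion)
Conditions: Et3N·3HF, MeCN, rt → 40 °C
Reagents that add atoms: none
Why: Fluoride-mediated desilylation frees the tertiary hydroxyl, and under these mildly acidic conditions C5 should equilibrate through the enol to the trans-fused epimer, in which C6 lies anti to the isopropyl group and the hydroxyl hydrogen-bonds to the C6 carbonyl.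

Step 13
Reactants: 19 4-hydroxy-7-ene-6,9-dione
Product: 20 4,6-dihydroxydauc-7-en-9-one (C6 hydroxyl syn to H5 and anti to the C4 hydroxyl)
Conditions: Me4NBH(OAc)3, MeCN/AcOH (1:1), −20 °C → rt
Reagents that add atoms: none
Why: Evans–Saksena reduction, in which the C4 hydroxyl binds boron and delivers hydride intramolecularly to the face of the C6 carbonyl on its own side, giving the 4,6-anti diol, while the C9 carbonyl has no hydroxyl within reach; only the trans-fused C5 epimer, with C6 and O4 cis on the five-membered ring, fits the cyclic transition state, so residual cis epimer should be funnelled through the enol.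

Step 14
Reactants: 20 4,6-dihydroxydauc-7-en-9-one; 21 (E)-4-acetoxycinnamic acid
Product: 23 O-acetate of the target (6-O-(E)-4-acetoxycinnamate of 20), via mixed anhydride 22 (not isolated)
Conditions: 21, 2,4,6-Cl3C6H2COCl, Et3N, PhMe, rt; then 20, DMAP, rt
Reagents that add atoms: none
Why: Yamaguchi esterification acylates the secondary allylic C6 hydroxyl with retention, the tertiary C4 hydroxyl being inert, and keeps the E alkene; the acetate masks the phenol.

Step 15
Reactants: 23 O-acetate of the target
Product: 24 target (CNP0310968.1)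
Conditions: K2CO3 (0.2 equiv), MeOH, 0 °C
Reagents that add atoms: none
Why: Base-catalysed methanolysis cleaves the aryl acetate (phenoxide leaving group) much faster than the alkyl cinnamate ester and releases the phenol without touching any stereocenter.

Compound list
1 | (S)-(+)-terpinen-4-ol | CC1=CC[C@](O)(C(C)C)CC1 | starting material
2 | (S)-terpinen-4-ol triethylsilyl ether | CC1=CC[C@](O[Si](CC)(CC)CC)(C(C)C)CC1 | intermediate
3 | (S)-3-isopropyl-6-oxo-3-(triethylsilyloxy)heptanal | CC(=O)CC[C@@](O[Si](CC)(CC)CC)(C(C)C)CC=O | intermediate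
4 | (R)-5-isopropyl-2-methyl-5-(triethylsilyloxy)cyclopent-1-ene-1-carbaldehyde | CC1=C(C=O)[C@](O[Si](CC)(CC)CC)(C(C)C)CC1 | intermediate
5 | (R)-triethyl[(1-isopropyl-3-methyl-2-vinylcyclopent-2-en-1-yl)oxy]silane | CC1=C(C=C)[C@](O[Si](CC)(CC)CC)(C(C)C)CC1 | intermediate
6 | benzyl acetoacetate | CC(=O)CC(=O)OCc1ccccc1 | starting material
7 | benzyl 2-diazo-3-oxobutanoate | CC(=O)C(=[N+]=[N-])C(=O)OCc1ccccc1 | intermediate
8 | benzyl 3-(tert-butyldimethylsilyloxy)-2-diazobut-3-enoate | C=C(O[Si](C)(C)C(C)(C)C)C(=[N+]=[N-])C(=O)OCc1ccccc1 | intermediate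
9 | cis-divinylcyclopropane (C8 R, C6 S; silyloxyvinyl and cyclopentenyl groups cis) | O=C(OCc1ccccc1)[C@]2(C(=C)O[Si](C)(C)C(C)(C)C)C[C@H]2C3=C(C)CC[C@@]3(O[Si](CC)(CC)CC)C(C)C | intermediate
10 | hydroazulene cycloadduct (C5=C6, C8=C9, CO2Bn on C8, OTBS on C9, OTES on C4, C1 methyl syn to O4) | O=C(OCc1ccccc1)C2=C(O[Si](C)(C)C(C)(C)C)C[C@@]3(C)CC[C@@](O[Si](CC)(CC)CC)(C(C)C)C3=CC2 | intermediate
11 | C6 alkylborane (C5 and C6 diastereomers) | O=C(OCc1ccccc1)C2=C(O[Si](C)(C)C(C)(C)C)C[C@@]3(C)CC[C@@](O[Si](CC)(CC)CC)(C(C)C)C3C(B)C2 | intermediate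
12 | C6 alcohol (C5 and C6 diastereomers) | O=C(OCc1ccccc1)C2=C(O[Si](C)(C)C(C)(C)C)C[C@@]3(C)CC[C@@](O[Si](CC)(CC)CC)(C(C)C)C3C(O)C2 | intermediate
13 | C6 ketone (C5 epimers) | O=C(OCc1ccccc1)C2=C(O[Si](C)(C)C(C)(C)C)C[C@@]3(C)CC[C@@](O[Si](CC)(CC)CC)(C(C)C)C3C(=O)C2 | intermediate
14 | tetrabutylammonium enolate of the β-keto ester | CCCC[N+](CCCC)(CCCC)CCCC.O=C(OCc1ccccc1)C2=C([O-])C[C@@]3(C)CC[C@@](O[Si](CC)(CC)CC)(C(C)C)C3C(=O)C2 | intermediate
15 | C8-methylated β-keto benzyl ester (C5 and C8 epimers) | O=C(OCc1ccccc1)C2(C)C(=O)C[C@@]3(C)CC[C@@](O[Si](CC)(CC)CC)(C(C)C)C3C(=O)C2 | intermediate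
16 | β-keto acid (C5 and C8 epimers) | OC(=O)C2(C)C(=O)C[C@@]3(C)CC[C@@](O[Si](CC)(CC)CC)(C(C)C)C3C(=O)C2 | intermediate
17 | 4-(triethylsilyloxy)-6,9-diketone with methyl on C8 (C5 and C8 epimers) | CC2C(=O)C[C@@]3(C)CC[C@@](O[Si](CC)(CC)CC)(C(C)C)C3C(=O)C2 | intermediate
18 | 4-(triethylsilyloxy)-7-ene-6,9-dione (C5 epimers) | CC1=CC(=O)C2[C@](C)(CC[C@@]2(O[Si](CC)(CC)CC)C(C)C)CC1=O | intermediate
19 | 4-hydroxy-7-ene-6,9-dione (trans-fused) | CC1=CC(=O)[C@@H]2[C@](C)(CC[C@@]2(O)C(C)C)CC1=O | intermediate
20 | 4,6-dihydroxydauc-7-en-9-one | CC1=C[C@H](O)[C@@H]2[C@](C)(CC[C@@]2(O)C(C)C)CC1=O | intermediate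
21 | (E)-4-acetoxycinnamic acid | CC(=O)Oc1ccc(/C=C/C(=O)O)cc1 | starting material
22 | mixed anhydride of 21 with 2,4,6-trichlorobenzoic acid | CC(=O)Oc1ccc(/C=C/C(=O)OC(=O)c2c(Cl)cc(Cl)cc2Cl)cc1 | intermediate
23 | O-acetate of the target | CC1=C[C@H](OC(=O)/C=C/c2ccc(OC(C)=O)cc2)[C@@H]2[C@](C)(CC[C@@]2(O)C(C)C)CC1=O | intermediate
24 | target, CNP0310968.1 | CC1=C[C@H](OC(=O)/C=C/c2ccc(O)cc2)[C@@H]2[C@](C)(CC[C@@]2(O)C(C)C)CC1=O | target

Total step count: 15. Longest linear sequence: 13 steps (steps 1 to 4 and 7 to 15).

Steps most likely to fail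

Step 7. The Cope rearrangement of the crowded cis-divinylcyclopropane may be slow, because the inward methyl group on C1 meets the cyclopropane. Prolonged heating could then divert material through ring opening or hydrogen shifts, and a mismatch between the catalyst and the C4 center could erode facial control. The fallback sets out from 5 and returns at 17; it brings the three-carbon unit in as an oxyallyl cation instead of a carbenoid. Diene 5 and 3-chlorobutan-2-one with Et3N in CF3CH2OH should give, by (4+3) cycloaddition, the cycloheptenone F1 (C9 ketone, methyl already on C8, C5=C6), whose C1 epimers, formed under substrate control only, would be separated. BH3·THF followed by NaBO3 should hydroborate C5=C6 and reduce the ketone to give the diol F2, and Dess–Martin periodinane should oxidise both hydroxyls to give 17.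

Step 8. Hydroboration of an alkene flanked by two quaternary carbons may be sluggish, which would let borane reduce the ester or attack the enol ether instead. The fallback sets out from 4 and returns at 13; it has the diene deliver the C6 oxygen. MeMgBr should add to 4 to give the allylic alcohol F3, Dess–Martin periodinane should give the methyl ketone F4, and TBSOTf/Et3N should give the 2-silyloxy diene F5. The same rhodium-catalysed (4+3) reaction with 8 should then give the bis(silyl enol ether) F6, and brief AcOH/THF/H2O should hydrolyse the simple C6 silyl enol ether in preference to the ester-conjugated one, giving 13.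

Step 13. Epimerisation at C5 may be incomplete under the acidic conditions, or hydride delivery may not be intramolecular and would then be poorly face-selective at C6. The fallback sets out from 19 and returns at 23; it sets C6 by inversion instead of by direct delivery. Narasaka–Prasad reduction (Et2BOMe, NaBH4, THF/MeOH, −78 °C) should give the syn diol F7, the C6 epimer of 20, through external hydride attack on the boron chelate. Mitsunobu esterification of F7 with 21 (PPh3, DIAD) should then invert C6 and give 23 directly.

Further compounds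
F1 | step 7 | oxyallyl (4+3) cycloadduct: 4-(triethylsilyloxy)dauc-5-en-9-one with methyl on C8 (C8 epimers) | CC1CC=C2[C@](C)(CC[C@@]2(O[Si](CC)(CC)CC)C(C)C)CC1=O
F2 | step 7 | 6,9-diol from hydroboration and ketone reduction (diastereomers at C5, C6, C8, C9) | CC1CC(O)C2[C@](C)(CC[C@@]2(O[Si](CC)(CC)CC)C(C)C)CC1O
F3 | step 8 | 1-[5-isopropyl-2-methyl-5-(triethylsilyloxy)cyclopent-1-en-1-yl]ethanol (carbinol epimers) | CC(O)C1=C(C)CC[C@@]1(O[Si](CC)(CC)CC)C(C)C
F4 | step 8 | 1-[5-isopropyl-2-methyl-5-(triethylsilyloxy)cyclopent-1-en-1-yl]ethanone | CC(=O)C1=C(C)CC[C@@]1(O[Si](CC)(CC)CC)C(C)C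
F5 | step 8 | 2-silyloxy diene: tert-butyldimethylsilyl enol ether of F4 | C=C(O[Si](C)(C)C(C)(C)C)C1=C(C)CC[C@@]1(O[Si](CC)(CC)CC)C(C)C
F6 | step 8 | bis(silyl enol ether) cycloadduct (OTBS on C6 and C9, benzyl ester on C8) | O=C(OCc1ccccc1)C2=C(O[Si](C)(C)C(C)(C)C)C[C@@]3(C)CC[C@@](O[Si](CC)(CC)CC)(C(C)C)C3=C(O[Si](C)(C)C(C)(C)C)C2
F7 | step 13 | C6 epimer of 20 (4,6-syn diol) | CC1=C[C@@H](O)[C@@H]2[C@](C)(CC[C@@]2(O)C(C)C)CC1=O
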